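## Structural features

The target 16 is a (2S)-flavanone: benzo ring A is fused to the oxygen heterocycle ring C (a chroman-4-one), and an unsubstituted phenyl ring B sits on C2. Ring A is fully differentiated: a free hydroxyl at C5 hydrogen-bonded to the C4 carbonyl, hydrogen at C6, a prenyl ether at O7 and a C-prenyl group at C8, directly beside the ring-fusion carbon C8a. C2 is the only stereocentre; it carries the aryl ether oxygen O1 and lies β to the carbonyl, so base, or a Lewis acid with heat, can open ring C by retro-oxa-Michael elimination to the achiral 2'-hydroxychalcone and erase it. The fragile groups are the two trisubstituted alkenes (no hydrogenolysis, no borane, no electrophilic halogen) and the allyl aryl ether at O7 (Claisen shift on heating, ionisation by strong acid or by zerovalent palladium). The real difficulty is twofold: four different substituents must be placed on ring A with full regiocontrol, and C2 must be made in one configuration and then never exposed, as a β-aryloxy ketone, to ring-opening conditions. The key step uses the fact that O1 joins the sp2 carbon C8a of ring A to the sp3 stereocentre C2. The O1–C8a bond can therefore be made from the aryl side, from a bromide at C8a, while the C2–O bond and its configuration are already in place and C4 is still a carbinol.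

## Logic of the disconnections

16 ⇒ 15. No skeletal bond is cut; a methoxymethyl acetal is placed on O5 (bond O5–CH2). A free phenol ortho to the benzylic carbinol would lose water to a quinone methide and would compete as a nucleophile in the copper step. The gain is one acidic site fewer in every earlier intermediate. The forward step must remove the acetal under acid mild enough to spare the prenyl ether, the alkenes and C2; the peri carbonyl helps.

15 ⇒ 14. The C4 carbonyl is traced back to a carbinol; the skeleton is unchanged. Ring C is thus closed with no enolisable ketone in the molecule. Either C4 epimer serves, so C4 never needs stereocontrol. The forward step needs a neutral oxidant that ignores alkenes and generates no base.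

14 ⇒ 13. The O1–C8a bond is cut. It is the only ring bond whose formation leaves every bond at C2 alone. Ring C opens to an acyclic 1,3-diol whose aryl part is an ordinary aryl bromide. The forward step must couple the (1S)-hydroxyl with a bromide flanked on both sides, in the presence of a second free hydroxyl, two alkenes and an allyl aryl ether.

13 ⇒ 12. The C–H bond at the phenyl carbinol is removed, giving a phenyl ketone. An aryl alkyl ketone is the best substrate class for catalytic asymmetric reduction. The only stereocentre becomes a choice of catalyst enantiomer. The reduction must be catalyst-controlled whatever the configuration of the neighbouring racemic carbinol, and the reductant must not add to the alkenes (borane would) or touch the C–Br bond.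

12 ⇒ 9 + 10 (through 11). The C3–C4 bond is cut (aldol). The β-hydroxy ketone is the natural retron. The result is two simple carbonyl compounds, and no selectivity is required because the new carbinol becomes the C4 carbonyl. The forward step needs kinetic conditions and a cold quench against retro-aldol cleavage and dehydration at a hindered aldehyde.

9 ⇒ 8. The O5–CH2 acetal bond is cut. The forward step must alkylate a hydrogen-bonded phenol without touching the aldehyde.

8 ⇒ 5 (through 6 and 7). The C8–CH2 bond of the C-prenyl group is cut and the prenyl unit is rejoined to O5. Direct C-prenylation would not distinguish the two free ring carbons, whereas the ether oxygen next to the formyl group is singled out by chelation. In 5 both oxygens carry the same group, and the one that migrates frees exactly the hydroxyl needed at O5. The forward step needs a Lewis acid that activates only the chelated ether, and a Cope relay that reaches the para carbon beside bromine before the ortho dienone enolises.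

5 ⇒ 3 + 4. Both O–CH2 bonds are cut. One alkylation that consumes two equivalents of 4 installs both the future ether and the future C-prenyl group. The forward step must force the hydrogen-bonded hydroxyl to react on oxygen.

3 ⇒ 1. The formyl carbon–aryl bond (C4–C4a) is cut. In symmetric 1 the two carbons flanking bromine are equivalent; one takes the formyl group and the other later receives the prenyl group. The forward step must formylate next to bromine and not between the hydroxyls.

## Other disconnections considered

Alternative 1: The cut is C4–C4a. Forward, the acid A2, (3S)-3-[3,5-bis(benzyloxy)phenoxy]-3-phenylpropanoic acid, would be activated as a mixed anhydride and would acylate the ring carbon ortho to its own ether oxygen, closing ring C as the dibenzyl flavanone A1.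
- In its favour: the aryl ether of A2 is symmetric, so both ortho carbons are equivalent and strongly activated. The ring arrives at the ketone level with no redox adjustment, and no hindered halide or transition metal is involved. On these three points it is better than the chosen plan.
- Against it here: A1 carries neither prenyl group. Hydrogenolysis to the dihydroxyflavanone A3 (possible only while no alkene is present), two O-prenylations (one at the hydrogen-bonded O5) and the europium-catalysed Claisen–Cope shift would all follow on a chiral, base-sensitive flavanone.
- Mechanistic risk: the acylating intermediate places an aryloxide leaving group β to an activated acyl carbon. β-Elimination and acid ionisation of the benzylic C2–O bond both threaten the stereocentre, and making A2 requires forming that benzylic C–O bond with inversion.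
- Comparison: both plans close the same ring with one bond. The chosen plan never touches a bond at C2 and carries the complete ring A substitution through the closure. In step count the two are about equal; the alternative may be one step shorter.

Alternative 2: The cut is C2–C3. Forward, the diazomethyl ketone A5 would lose nitrogen on a chiral dirhodium tetracarboxylate, Rh2(O2CR)4. The carbene at C3 would insert into a benzylic C–H bond of the O-benzyl group on C8a and give the acetate A4, with C2 set by the catalyst.
- In its favour: every ring A substituent is in place before closure, and ring and stereocentre are made in one step (the chosen key step makes no stereocentre). A4 is one mild deacetylation from 16, against two steps after the chosen key step. On convergence and on the end game it is better.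
- Against it here: an acceptor-only carbene of divalent rhodium is unselective. Attack of the ether oxygen lone pair to give a five-membered oxonium ylide, followed by a benzyl shift, is geometrically easier than the six-membered insertion. The two prenyl alkenes invite cyclopropanation, and the configuration at C2 would rest entirely on facial selection by the catalyst, which is usually modest for this carbene class.
- Further cost: A5 needs a diazomethane-type reagent on a doubly ortho-substituted acid derivative that also bears an aryl acetate.
- Comparison: the chosen plan sets C2 with a well-understood ketone reduction and closes the ring with a reaction that cannot change C2. The alternative is shorter after the key step but weaker in chemoselectivity and enantiocontrol.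

Alternative 3: The cuts are O1–C8a and C4–C4a. Forward, fluoride would release the aryne from the silyl triflate A7. The alkoxide of the hydroxy amide A8 would add at the aryne carbon remote from the neighbouring alkoxy group, and the aryl anion formed beside that group would attack the amide carbonyl, giving the flavanone A6.
- In its favour: two bonds and the ring are formed in one step (better than the single bond of the chosen key step). The alkoxy group directs the regiochemistry, and, as in the chosen plan, the C2–O bond is made beforehand and not touched (equal on this point).
- Against it here: the ring is formed at the ketone level in a basic fluoride medium, where the alkoxide of A8 can undergo retro-aldol cleavage and A6 can open by β-elimination. A7 needs several steps of its own. A6 again lacks both prenyl groups, so the route would pass through A3 and the same late prenylation sequence as in alternative 1.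
- Comparison: it is more efficient in bonds per step, but longer overall and less secure for C2 than a closure at the carbinol level.

Key step: step 7

Remarks on the chemistry:
- Abbreviations: prenyl = 3-methylbut-2-en-1-yl; MOM = methoxymethyl; fod = 6,6,7,7,8,8,8-heptafluoro-2,2-dimethyloctane-3,5-dionate; TsDPEN = N-tosyl-1,2-diphenylethane-1,2-diamine.
- Structure check: 13 and 14 map atom for atom onto 16 (Br at C8a, C-prenyl at C8, prenyl ether at O7, acetal at O5). The descriptor S holds from 13 to 16 because the priority order O > phenyl > CH2 > H never changes. No structure needs correction.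
- Design choice 1: the phenyl ketone is reduced by transfer hydrogenation and not by borane. Borane adds to the two trisubstituted alkenes, and, bound to the free carbinol as an alkoxyborane, it can deliver hydride under substrate control and so erode C2.
- Design choice 2: the diol enters the key step unprotected, because a silyl group on a 1,3-diol would migrate to the C2 oxygen under hot carbonate.
- Assumption: 13 and 14 are carried as mixtures of C4 epimers, since C4 becomes sp2 in step 8.

## Route

Step 1
Reactants: 1 5-bromoresorcinol (5-bromobenzene-1,3-diol)
Product: 3 2-bromo-4,6-dihydroxybenzaldehyde, via iminium chloride 2 (not isolated)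
Conditions: POCl3, DMF, MeCN, 0 °C to rt; then H2O, 50 °C
Reagents that add atoms: N,N-dimethylformamide CN(C)C=O (formyl carbon); water O (carbonyl oxygen)
Why: Vilsmeier–Haack formylation; the bulky chloroiminium ion attacks a resorcinol para to one hydroxyl and ortho to the other, which here is the carbon next to bromine, the carbon between the two hydroxyls being the usual minor site, and hydrolysis of 2 releases the aldehyde.

Step 2
Reactants: 3 2-bromo-4,6-dihydroxybenzaldehyde; 4 prenyl bromide (1-bromo-3-methylbut-2-ene), two equivalents consumed in all
Product: 5 2-bromo-4,6-bis(prenyloxy)benzaldehyde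
Conditions: 4 (2.5 equiv), K2CO3 (3 equiv), DMF, rt to 50 °C
Reagents that add atoms: prenyl bromide CC(C)=CCBr (the second equivalent of 4, which supplies the second prenyl group)
Why: Twofold Williamson ether synthesis, one molecule of 4 per hydroxyl; carbonate in DMF ionises both phenols, the free one should react at room temperature and the hydrogen-bonded one on gentle warming, and SN2 attack at the primary allylic carbon gives the unrearranged prenyl ethers.

Step 3
Reactants: 5 2-bromo-4,6-bis(prenyloxy)benzaldehyde
Product: 8 2-bromo-6-hydroxy-3-prenyl-4-(prenyloxy)benzaldehyde, via ortho-dienone 6 (not isolated), via para-dienone 7 (not isolated)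
Conditions: Eu(fod)3 (10 mol%), CHCl3, 65 °C
Reagents that add atoms: none
Why: Lewis-acid-catalysed aromatic Claisen rearrangement followed by a Cope rearrangement (para-Claisen–Cope); trivalent europium chelates the formyl oxygen and the adjacent ether oxygen, so only that ether enters the first [3,3] shift to the free ortho carbon (6), the second [3,3] shift carries the unit, again as a normal prenyl group, to the para carbon beside bromine (7), and enolisation gives 8, while the unchelated ether is thermally inert at this temperature.

Step 4
Reactants: 8 2-bromo-6-hydroxy-3-prenyl-4-(prenyloxy)benzaldehyde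
Product: 9 2-bromo-6-(methoxymethoxy)-3-prenyl-4-(prenyloxy)benzaldehyde
Conditions: MOMCl, i-Pr2NEt, CH2Cl2, 0 °C to rt
Reagents that add atoms: chloromethyl methyl ether COCCl
Why: O-alkylation of the only acidic site by an α-chloro ether through its oxocarbenium ion (acetal protection); the acetal formed is stable to the enolate, to hot carbonate and to the later oxidant.

Step 5
Reactants: 9 2-bromo-6-(methoxymethoxy)-3-prenyl-4-(prenyloxy)benzaldehyde; 10 acetophenone
Product: 12 3-[2-bromo-6-(methoxymethoxy)-3-prenyl-4-(prenyloxy)phenyl]-3-hydroxy-1-phenylpropan-1-one (racemic), via lithium enolate 11 (not isolated)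
Conditions: LiN(i-Pr)2, 10, THF, −78 °C; then 9, −78 °C; AcOH, −78 °C
Reagents that add atoms: none
Why: Kinetic aldol addition of a preformed lithium enolate to an aldehyde without α-hydrogen; the ortho acetal oxygen can chelate lithium in the aldolate, the cold acidic quench prevents retro-aldol cleavage and dehydration, and the new carbinol centre is left racemic on purpose because it becomes the C4 carbonyl.

Step 6
Reactants: 12 3-[2-bromo-6-(methoxymethoxy)-3-prenyl-4-(prenyloxy)phenyl]-3-hydroxy-1-phenylpropan-1-one
Product: 13 (1S)-3-[2-bromo-6-(methoxymethoxy)-3-prenyl-4-(prenyloxy)phenyl]-1-phenylpropane-1,3-diol (both C3 epimers)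
Conditions: RuCl[(S,S)-TsDPEN](p-cymene) (2 mol%), HCO2H/Et3N (1:1), CH2Cl2, 30 °C
Reagents that add atoms: none
Why: Noyori asymmetric transfer hydrogenation; the ruthenium hydride and the ligand N–H deliver H− and H+ in an outer-sphere six-membered transition state whose face is fixed by the CH/π contact between the p-cymene ligand and the phenyl ring of the ketone, so the (S,S) catalyst should give the (1S)-carbinol from both enantiomers of 12, with alkenes, bromide and acetal untouched.

Step 7
Reactants: 13 (1S)-3-[2-bromo-6-(methoxymethoxy)-3-prenyl-4-(prenyloxy)phenyl]-1-phenylpropane-1,3-diol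
Product: 14 (2S)-5-(methoxymethoxy)-8-prenyl-7-(prenyloxy)flavan-4-ol (both C4 epimers)
Conditions: CuI (10 mol%), 3,4,7,8-tetramethyl-1,10-phenanthroline (20 mol%), Cs2CO3, toluene (0.05 M), 110 °C
Reagents that add atoms: none
Why: Mechanism: carbonate and the phenanthroline-ligated monovalent copper convert the (1S)-hydroxyl, the future O1, into a copper alkoxide; the C–Br bond at the future C8a, held next to the metal by the tether, adds to give an aryl alkoxide of trivalent copper, and C–O reductive elimination forms O1–C8a and returns monovalent copper. The closest known reaction type is the intramolecular Ullmann-type etherification of aryl halides with secondary alcohols that gives chromans. Ring C closes as a six-membered ring by exo attack of the tethered oxygen on the ipso carbon (6-exo closure through a seven-membered cupracycle). No stereocentre is formed; C2 keeps its S configuration because neither its C–O nor its C–H bond is touched and no carbonyl is present that would allow retro-aldol cleavage or β-elimination, while C4 stays an epimer mixture that step 8 removes. The selectivity needed is between the two hydroxyls, and ring size secures it, since closure through the C4 oxygen would give a four-membered benzoxete. Intermolecular etherification is held back by dilution, and the electron-rich tetramethylphenanthroline is chosen to speed addition of the hindered, electron-rich bromide beside the C8 prenyl group. Copper is preferred to palladium because it does not ionise the allyl aryl ether or bind the alkenes.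

Step 8
Reactants: 14 (2S)-5-(methoxymethoxy)-8-prenyl-7-(prenyloxy)flavan-4-ol
Product: 15 (2S)-5-(methoxymethoxy)-8-prenyl-7-(prenyloxy)flavan-4-one
Conditions: Dess–Martin periodinane, NaHCO3, CH2Cl2, 0 °C to rt
Reagents that add atoms: none
Why: Dess–Martin oxidation; ligand exchange of the C4 carbinol on pentavalent iodine and internal removal of the C4 hydrogen give the ketone from both epimers, and the buffered neutral medium spares alkenes, allyl ether and acetal and offers no base that could open ring C.

Step 9
Reactants: 15 (2S)-5-(methoxymethoxy)-8-prenyl-7-(prenyloxy)flavan-4-one
Product: 16 (2S)-5-hydroxy-8-prenyl-7-(prenyloxy)flavan-4-one (CNP0292726.1)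
Conditions: HCl (1.25 M in MeOH), MeOH/THF, 0 °C to rt
Reagents that add atoms: none
Why: Acid-catalysed acetal exchange with methanol; the acetal lies peri to the C4 carbonyl and the freed hydroxyl is captured in a hydrogen bond, so cleavage should be fast under acid too mild to ionise the prenyl ether, cyclise the alkenes or open ring C.

## Compound list

1 | 5-bromoresorcinol (5-bromobenzene-1,3-diol) | Oc1cc(O)cc(Br)c1 | starting material
2 | N-[(2-bromo-4,6-dihydroxyphenyl)methylidene]-N-methylmethanaminium chloride, not isolated | C[N+](C)=Cc1c(O)cc(O)cc1Br.[Cl-] | intermediate
3 | 2-bromo-4,6-dihydroxybenzaldehyde | O=Cc1c(O)cc(O)cc1Br | intermediate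
4 | prenyl bromide (1-bromo-3-methylbut-2-ene) | CC(C)=CCBr | starting material
5 | 2-bromo-4,6-bis[(3-methylbut-2-en-1-yl)oxy]benzaldehyde | O=Cc1c(Br)cc(OCC=C(C)C)cc1OCC=C(C)C | intermediate
6 | 2-bromo-5-(2-methylbut-3-en-2-yl)-4-[(3-methylbut-2-en-1-yl)oxy]-6-oxocyclohexa-1,3-diene-1-carbaldehyde (ortho-dienone, racemic, not isolated) | O=CC1=C(Br)C=C(OCC=C(C)C)C(C(C)(C)C=C)C1=O | intermediate
7 | 2-bromo-3-(3-methylbut-2-en-1-yl)-4-[(3-methylbut-2-en-1-yl)oxy]-6-oxocyclohexa-1,4-diene-1-carbaldehyde (para-dienone, racemic, not isolated) | O=CC1=C(Br)C(CC=C(C)C)C(OCC=C(C)C)=CC1=O | intermediate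
8 | 2-bromo-6-hydroxy-3-(3-methylbut-2-en-1-yl)-4-[(3-methylbut-2-en-1-yl)oxy]benzaldehyde | O=Cc1c(O)cc(OCC=C(C)C)c(CC=C(C)C)c1Br | intermediate
9 | 2-bromo-6-(methoxymethoxy)-3-(3-methylbut-2-en-1-yl)-4-[(3-methylbut-2-en-1-yl)oxy]benzaldehyde | COCOc1cc(OCC=C(C)C)c(CC=C(C)C)c(Br)c1C=O | intermediate
10 | acetophenone | CC(=O)c1ccccc1 | starting material
11 | lithium 1-phenylethen-1-olate (lithium enolate of 10, not isolated) | [Li]OC(=C)c1ccccc1 | intermediate
12 | 3-[2-bromo-6-(methoxymethoxy)-3-(3-methylbut-2-en-1-yl)-4-[(3-methylbut-2-en-1-yl)oxy]phenyl]-3-hydroxy-1-phenylpropan-1-one (racemic) | CC(C)=CCOc1cc(OCOC)c(C(O)CC(=O)c2ccccc2)c(Br)c1CC=C(C)C | intermediate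
13 | (1S)-3-[2-bromo-6-(methoxymethoxy)-3-(3-methylbut-2-en-1-yl)-4-[(3-methylbut-2-en-1-yl)oxy]phenyl]-1-phenylpropane-1,3-diol (both C3 epimers) | CC(C)=CCOc1cc(OCOC)c(C(O)C[C@H](O)c2ccccc2)c(Br)c1CC=C(C)C | intermediate
14 | (2S)-5-(methoxymethoxy)-8-(3-methylbut-2-en-1-yl)-7-[(3-methylbut-2-en-1-yl)oxy]-2-phenyl-3,4-dihydro-2H-chromen-4-ol (both C4 epimers) | CC(C)=CCOc1cc(OCOC)c2c(c1CC=C(C)C)O[C@H](c1ccccc1)CC2O | intermediate
15 | (2S)-5-(methoxymethoxy)-8-(3-methylbut-2-en-1-yl)-7-[(3-methylbut-2-en-1-yl)oxy]-2-phenyl-2,3-dihydro-4H-chromen-4-one | CC(C)=CCOc1cc(OCOC)c2c(c1CC=C(C)C)O[C@H](c1ccccc1)CC2=O | intermediate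
16 | (2S)-5-hydroxy-8-(3-methylbut-2-en-1-yl)-7-[(3-methylbut-2-en-1-yl)oxy]-2-phenyl-2,3-dihydro-4H-chromen-4-one (CNP0292726.1) | CC(C)=CCOc1cc(O)c2c(c1CC=C(C)C)O[C@H](c1ccccc1)CC2=O | target

## Step count and least certain steps

Total step count: 9. Longest linear sequence: 9 steps (1 to 16); 4 and 10 are bought and enter in steps 2 and 5, with 4 used twice over in step 2.

Step 7 (key step). The most likely failure is slow addition of the C–Br bond to copper, because the bromide is electron-rich and flanked by the prenyl group and the tether. Reduction of the C–Br bond with the carbinols as hydride donors, copper-mediated oxidation of the C4 carbinol and intermolecular etherification could then take over. Fallback (sets out from 13, comes back at 14): the leaving group is changed before ring closure. Double deprotonation of 13 with n-BuLi at −78 °C, bromine–lithium exchange with t-BuLi and quenching of the aryllithium with 1,2-diiodoethane should give (1S)-3-[2-iodo-6-(methoxymethoxy)-3-prenyl-4-(prenyloxy)phenyl]-1-phenylpropane-1,3-diol F1. The C–I bond adds to monovalent copper far more readily, so closure with CuI, 1,10-phenanthroline and Cs2CO3 should then proceed at 80–90 °C to 14. The sequence under step 3 removes the ortho prenyl group altogether and is the second line of defence.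

Step 3. The Cope relay must reach a carbon flanked by bromine and an ether before the ortho dienone 6 enolises; if enolisation wins, the reverse-prenyl group stays on the wrong carbon. An aldehyde is also a weaker chelating partner for trivalent europium than the ketones on which this shift is usually run, so the second ether could rearrange as well. Fallback (sets out from 5, comes back at 16): the rearrangement is postponed until ring C exists. Aldol addition of 11 to 5 should give 3-[2-bromo-4,6-bis(prenyloxy)phenyl]-3-hydroxy-1-phenylpropan-1-one F2. Transfer hydrogenation as in step 6 should give (1S)-3-[2-bromo-4,6-bis(prenyloxy)phenyl]-1-phenylpropane-1,3-diol F3. Copper-catalysed closure as in step 7, now at a bromide with a single ortho substituent, should give (2S)-5,7-bis(prenyloxy)flavan-4-ol F4, and Dess–Martin oxidation should give (2S)-5,7-bis(prenyloxy)flavanone F5. Eu(fod)3 in CHCl3 should then move the O5 prenyl group, chelated to the C4 carbonyl, through the same Claisen–Cope relay to C8 and deliver 16 directly. This sequence needs no acetal and is two steps shorter. It is held in reserve for two reasons: it closes ring C on a substrate without the C8 prenyl group, which is not the precursor this plan is built around, and it exposes the finished stereocentre to a Lewis acid at 65 °C, where reversible opening of ring C would erode C2.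

Step 6. The benzylic carbinol of 12 sits on an electron-rich ring and could ionise or dehydrate in the formic acid medium, and the amine could promote retro-aldol cleavage. A mismatched pairing of catalyst and one enantiomer of 12 would lower the selectivity at C1, and this would reappear as lower enantiomeric purity of 16 once C4 is flattened. Fallback (sets out from 12, comes back at 13): the hydroxyl is masked and a boron hydride is used in the cold. Et3SiOTf and 2,6-lutidine at −78 °C should give 3-[2-bromo-6-(methoxymethoxy)-3-prenyl-4-(prenyloxy)phenyl]-1-phenyl-3-[(triethylsilyl)oxy]propan-1-one F6. Corey–Bakshi–Shibata reduction with the (R)-B-methyl oxazaborolidine and catecholborane in toluene at −78 °C, a reductant that leaves trisubstituted alkenes alone, should give (1S)-3-[2-bromo-6-(methoxymethoxy)-3-prenyl-4-(prenyloxy)phenyl]-1-phenyl-3-[(triethylsilyl)oxy]propan-1-ol F7. Bu4NF in THF should then return 13.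

Step 1. The electrophile could attack the carbon between the two hydroxyls, formylate oxygen, or react twice, because the free resorcinol is very reactive and its regiochemistry rests on analogy. Fallback (sets out from 1, comes back at 3): O-methylation with MeI and K2CO3 should give 1-bromo-3,5-dimethoxybenzene F8. Vilsmeier–Haack formylation of this ether, whose preference for the carbon next to bromine is well established, should give 2-bromo-4,6-dimethoxybenzaldehyde F9. Demethylation with BBr3 in CH2Cl2 should return 3.

## Further compounds

F1 | step 7 | (1S)-3-[2-iodo-6-(methoxymethoxy)-3-(3-methylbut-2-en-1-yl)-4-[(3-methylbut-2-en-1-yl)oxy]phenyl]-1-phenylpropane-1,3-diol | CC(C)=CCOc1cc(OCOC)c(C(O)C[C@H](O)c2ccccc2)c(I)c1CC=C(C)C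
F2 | step 3 | 3-[2-bromo-4,6-bis[(3-methylbut-2-en-1-yl)oxy]phenyl]-3-hydroxy-1-phenylpropan-1-one (racemic) | CC(C)=CCOc1cc(Br)c(C(O)CC(=O)c2ccccc2)c(OCC=C(C)C)c1
F3 | step 3 | (1S)-3-[2-bromo-4,6-bis[(3-methylbut-2-en-1-yl)oxy]phenyl]-1-phenylpropane-1,3-diol (both C3 epimers) | CC(C)=CCOc1cc(Br)c(C(O)C[C@H](O)c2ccccc2)c(OCC=C(C)C)c1
F4 | step 3 | (2S)-5,7-bis[(3-methylbut-2-en-1-yl)oxy]-2-phenyl-3,4-dihydro-2H-chromen-4-ol (both C4 epimers) | CC(C)=CCOc1cc(OCC=C(C)C)c2c(c1)O[C@H](c1ccccc1)CC2O
F5 | step 3 | (2S)-5,7-bis[(3-methylbut-2-en-1-yl)oxy]-2-phenyl-2,3-dihydro-4H-chromen-4-one | CC(C)=CCOc1cc(OCC=C(C)C)c2c(c1)O[C@H](c1ccccc1)CC2=O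
F6 | step 6 | 3-[2-bromo-6-(methoxymethoxy)-3-(3-methylbut-2-en-1-yl)-4-[(3-methylbut-2-en-1-yl)oxy]phenyl]-1-phenyl-3-[(triethylsilyl)oxy]propan-1-one (racemic) | CC(C)=CCOc1cc(OCOC)c(C(O[Si](CC)(CC)CC)CC(=O)c2ccccc2)c(Br)c1CC=C(C)C
F7 | step 6 | (1S)-3-[2-bromo-6-(methoxymethoxy)-3-(3-methylbut-2-en-1-yl)-4-[(3-methylbut-2-en-1-yl)oxy]phenyl]-1-phenyl-3-[(triethylsilyl)oxy]propan-1-ol (both C3 epimers) | CC(C)=CCOc1cc(OCOC)c(C(O[Si](CC)(CC)CC)C[C@H](O)c2ccccc2)c(Br)c1CC=C(C)C
F8 | step 1 | 1-bromo-3,5-dimethoxybenzene | COc1cc(OC)cc(Br)c1
F9 | step 1 | 2-bromo-4,6-dimethoxybenzaldehyde | COc1cc(OC)c(C=O)c(Br)c1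
A1 | alternative 1 | (2S)-5,7-bis(benzyloxy)flavanone | O=C1C[C@@H](c2ccccc2)Oc2cc(OCc3ccccc3)cc(OCc3ccccc3)c21
A2 | alternative 1 | (3S)-3-[3,5-bis(benzyloxy)phenoxy]-3-phenylpropanoic acid | OC(=O)C[C@H](Oc1cc(OCc2ccccc2)cc(OCc2ccccc2)c1)c1ccccc1
A3 | alternative 1 | (2S)-5,7-dihydroxyflavanone | O=C1C[C@@H](c2ccccc2)Oc2cc(O)cc(O)c21
A4 | alternative 2 | (2S)-5-acetoxy-7-(prenyloxy)-8-prenylflavanone | CC(C)=CCOc1cc(OC(C)=O)c2c(c1CC=C(C)C)O[C@H](c1ccccc1)CC2=O
A5 | alternative 2 | 1-[6-acetoxy-2-(benzyloxy)-3-(3-methylbut-2-en-1-yl)-4-[(3-methylbut-2-en-1-yl)oxy]phenyl]-2-diazoethan-1-one | CC(C)=CCOc1cc(OC(C)=O)c(C(=O)C=[N+]=[N-])c(OCc2ccccc2)c1CC=C(C)C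
A6 | alternative 3 | (2S)-5,7-bis(methoxymethoxy)flavanone | COCOc1cc(OCOC)c2c(c1)O[C@H](c1ccccc1)CC2=O
A7 | alternative 3 | 3,5-bis(methoxymethoxy)-2-(trimethylsilyl)phenyl trifluoromethanesulfonate | COCOc1cc(OCOC)c([Si](C)(C)C)c(OS(=O)(=O)C(F)(F)F)c1
A8 | alternative 3 | (3S)-3-hydroxy-N-methoxy-N-methyl-3-phenylpropanamide | CON(C)C(=O)C[C@H](O)c1ccccc1
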